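Two constants of this flask can be read from its earlier runs, a ratio and a time, and together they give the end state and the approach to it.

all flasks: substrate 0.30 M

|  | reagent | capture agent | remark | time |
|---|---|---|---|---|
| south | 0.74 equiv | 0.090 M | run made earlier |  |
| north-west | 1.7 equiv | 0.090 M | run made earlier |  |
| epsilon | 1.10 equiv | 0.0900 M |  | 36 h |
| alpha | 1.10 equiv | 0.0900 M |  | 12 h |
| delta | 1.10 equiv | 0.0900 M |  | 110 h |

| run | time / h | substrate / % | target / % | side product / % | intermediate C / % | intermediate A / % | trapped intermediate / % |
|---|---|---|---|---|---|---|---|
| south | 1.33 | 58.1 | 5.4 | 0.3 | 3.2 | 28.5 | 0.6 |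
| south | 3.00 | 30.7 | 13.4 | 0.6 | 10.9 | 40.7 | 2.5 |
| south | 4.00 | 21.2 | 16.7 | 0.8 | 16.9 | 41.4 | 2.4 |
| south | 6.00 | 9.3 | 19.3 | 3.1 | 26.4 | 37.1 | 4.0 |
| south | 8.00 | 3.7 | 20.6 | 5.2 | 33.8 | 30.9 | 5.0 |
| south | 10.0 | 1.5 | 20.7 | 7.5 | 39.5 | 23.1 | 5.7 |
| north-west | 1.33 | 49.8 | 11.8 | 0 | 2.0 | 27.1 | 0.3 |
| north-west | 3.00 | 21.2 | 27.0 | 0.2 | 10.2 | 34.9 | 1.8 |
| north-west | 4.00 | 12.3 | 32.0 | 1.7 | 13.9 | 34.4 | 2.2 |
| north-west | 6.00 | 4.5 | 37.0 | 3.2 | 22.3 | 29.3 | 3.2 |
| north-west | 8.00 | 1.4 | 38.6 | 3.9 | 28.1 | 21.7 | 4.7 |
| north-west | 10.0 | 0.6 | 38.8 | 6.3 | 31.8 | 16.8 | 5.7 |

(readings scatter by 0.5 percentage points)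

- which of these there is most of at the end, counted by the substrate in it, epsilon (trapped intermediate / intermediate C / target / intermediate A / side product)
- which of these there is most of at the end, counted by the substrate in it, alpha (trapped intermediate / intermediate C / target / intermediate A / side product)
- which of these there is most of at the end, counted by the substrate in it, delta (trapped intermediate / intermediate C / target / intermediate A / side product)
- final amount of the leader among these, as a percentage of the substrate charged, in epsilon
- final amount of the leader among these, as a percentage of the substrate charged, in alpha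
- final amount of the leader among these, as a percentage of the substrate charged, in delta

- the numbers in the tables scatter with a standard deviation of 0.5 percentage points

Target stops rising in both runs as substrate dies away, moving from 20.6% to 20.7% in south and from 38.6% to 38.8% in north-west, so the substrate seems to meet a fork early. The odds of target against the rest of the charge, divided by the equivalents of reagent, are 0.353 in south and 0.373 in north-west. Their mean, 0.363, is the fork factor, a selectivity factor. At 1.10 equiv the factor gives a target share of 28.5%. The objection is that reagent is consumed, so the odds could drift. But at one reagent per target, south has used 28.0% of its reagent and north-west 22.8%, and the new recipe comes to 25.9%, so it lies between them.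

Of what passes the other way, the trapped share at the last readings averages 11.9%, and the remainder must end as side product, so the ceiling is 63.0%. South has spent 19.0% of its capture agent, yet a trapped share lowered by that fraction lifts the ceiling by just 1.6 points.

The approach is slower. Side product gained, set against the time integral of intermediate C, gives a time constant of 26.4 h in south but 31.8 h in north-west, a gap to be expected from such small gains, so the mean 29.1 h serves. The stages before it add a lag of 9.17 h, read from the late decay of substrate and intermediate A in south. My reckoning therefore puts side product at 37.9% after 36 h, which is more than target, and at 61.0% after 110 h. For alpha at 12 h, the tail of south, extended and scaled down to the smaller non-target remainder, gives intermediate C 39.6%, more than target.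

The forecast names intermediate C at 39.5% for alpha, side product at 40% for epsilon and side product at 61% for delta, and it too starts from the fork: “reagent-dependent branch gives target”. Its epsilon figure stands above mine.

The flask gives intermediate C at 38.3% in alpha, side product at 39.2% in epsilon and side product at 60.8% in delta.

    substrate → intermediate A (k = 0.00520 /min)
    substrate + reagent → intermediate B (k = 0.00760 /M/min)
    intermediate A → intermediate C (k = 0.00240 /min)
    intermediate C → side product (k = 6.20 × 10⁻⁴ /min)
    intermediate B → target (k = 0.0220 /min)
    capture agent + intermediate A → trapped intermediate (k = 0.00420 /M/min)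

Delta's target of 29.3% corresponds to a fork factor of 0.377. A neighbour of delta, charged with 4.40 equiv of reagent, gets the same reckoning: the carried factor gives a target share of 61.5% and a ceiling of 33.9%. That flask ends with target in the lead at 64.1%, while side product stands at 30.6% and intermediate C at 0.709%.

(The numbers in the tables are calculated for an exercise; scatter was added.)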